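Ring A is opened at C2–C3 (labdane numbering), a methylene–methylene bond flanked by the gem-dimethyl carbon C4 and, one carbon away, the quaternary C10. These two quaternary centres let each olefin terminus arrive as a simple allyl unit (allyl on C10, 1,1-dimethylallyl on C5) and favour closure. The precursor is a ring B cyclohexene (C5=C6) carrying both groups, built from yeast-desymmetrised 2-allyl-2-methylcyclohexane-1,3-dione. Ring-closing metathesis with in-situ hydrogenation forges C2–C3 and delivers saturated ring A in one operation, while the hindered C5=C6 olefin survives for α-face hydroboration (5α-H, 6α-OH). The C9 carbonyl then brings in the C8 methyl, the 9α-hydroxyl and the butenolide side chain.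

Key step: step 7

Remark: labdane numbering is used for the target and for the corresponding carbons of every intermediate (ring A = C1–C5 and C10, C4 gem-dimethyl, ring B = C5–C10, side chain C11–C16 on C9); α is the face opposite the C10 methyl.

Step 1
Reactants: 1 2-methylcyclohexane-1,3-dione; 2 allyl bromide
Product: 3 2-methyl-2-(prop-2-en-1-yl)cyclohexane-1,3-dione
Conditions: allyl bromide, 1 M aq. NaOH, rt
Reagents that add atoms: allyl bromide (2), C=CCBr
Why: C-alkylation of the stabilised enolate of the cyclic 1,3-diketone (SN2 on allyl bromide) in water, where C- is favoured over O-allylation; the product is achiral.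

Step 2
Reactants: 3 2-methyl-2-(prop-2-en-1-yl)cyclohexane-1,3-dione
Product: 4 (2S,3S)-3-hydroxy-2-methyl-2-(prop-2-en-1-yl)cyclohexan-1-one
Conditions: baker's yeast (Saccharomyces cerevisiae), sucrose, H2O, 30 °C; chromatography
Reagents that add atoms: none
Why: Enantiotopic-group-selective ketone reduction by the yeast dehydrogenases should give the (2S,3S)-ketol, which fixes the quaternary carbon (future C10) as S; the minor (2R,3S) diastereomer from reduction of the other carbonyl is removed by chromatography.

Step 3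
Reactants: 4 (2S,3S)-3-hydroxy-2-methyl-2-(prop-2-en-1-yl)cyclohexan-1-one
Product: 5 (6S,7S)-6-methyl-6-(prop-2-en-1-yl)-1,4-dioxaspiro[4.5]decan-7-ol
Conditions: ethylene glycol, p-TsOH·H2O (cat.), benzene, reflux (Dean–Stark)
Reagents that add atoms: ethylene glycol, OCCO
Why: Acid-catalysed ketalisation with azeotropic water removal masks the remaining ketone (future C9), so the two oxygenated carbons flanking the quaternary centre stay differentiated; no stereocentre is touched.

Step 4
Reactants: 5 (6S,7S)-6-methyl-6-(prop-2-en-1-yl)-1,4-dioxaspiro[4.5]decan-7-ol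
Product: 6 (6S)-6-methyl-6-(prop-2-en-1-yl)-1,4-dioxaspiro[4.5]decan-7-one
Conditions: Dess–Martin periodinane, pyridine, CH2Cl2, rt
Reagents that add atoms: none
Why: Dess–Martin oxidation turns the secondary carbinol into the ketone (future C5) under buffered conditions that spare ketal and olefin; the quaternary α-carbon cannot epimerise, so the S configuration of the future C10 is retained.

Step 5
Reactants: 6 (6S)-6-methyl-6-(prop-2-en-1-yl)-1,4-dioxaspiro[4.5]decan-7-one; 7 prenylmagnesium chloride
Product: 8 (6S,7R)-6-methyl-7-(2-methylbut-3-en-2-yl)-6-(prop-2-en-1-yl)-1,4-dioxaspiro[4.5]decan-7-ol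
Conditions: prenylmagnesium chloride (1.5 equiv), THF, −78 °C; cold aqueous quench (H2O/NH4Cl)
Reagents that add atoms: prenylmagnesium chloride (7), CC(C)=CC[Mg]Cl
Why: Allylic Grignard addition through a six-membered SE2' transition state delivers the 1,1-dimethylallyl group (future C4 and C3) to the hindered carbonyl, low temperature preventing reversal to the linear prenyl adduct; the new carbinol centre, drawn with the hydroxyl trans to the ring methyl, is erased in step 6, so either epimer serves.

Step 6
Reactants: 8 (6S,7R)-6-methyl-7-(2-methylbut-3-en-2-yl)-6-(prop-2-en-1-yl)-1,4-dioxaspiro[4.5]decan-7-ol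
Product: 9 (6S)-6-methyl-7-(2-methylbut-3-en-2-yl)-6-(prop-2-en-1-yl)-1,4-dioxaspiro[4.5]dec-7-ene
Conditions: SOCl2, pyridine, CH2Cl2, −20 → 0 °C
Reagents that add atoms: none
Why: Dehydration via the chlorosulfite with pyridine-mediated E2 elimination can only place the olefin between C5 and C6 because C4 and C10 are quaternary; the basic medium suppresses cationic 1,2-shifts, and the carbinol stereocentre disappears.

Step 7
Reactants: 9 (6S)-6-methyl-7-(2-methylbut-3-en-2-yl)-6-(prop-2-en-1-yl)-1,4-dioxaspiro[4.5]dec-7-ene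
Product: 11 (10S)-4,4,10-trimethyl-Δ5-octalin-9-one ethylene ketal, via ring-closed diene 10 (not isolated)
Conditions: RuCl2(=CHPh)(PCy3)(H2IMes) (second-generation Grubbs catalyst, 5 mol %), toluene, 60 °C, ethene purged; then H2 (4 atm), 50 °C
Reagents that add atoms: none
Why: The ruthenium alkylidene loads onto the unhindered allyl terminus on C10 and engages the neopentyl vinyl group on C4 in a [2+2]/retro-[2+2] sequence that expels ethene and forges C2=C3; admitting H2 then turns the same ruthenium species into a hydride that saturates this new cis-disubstituted olefin. The closest known reaction type is tandem ring-closing metathesis–hydrogenation with one ruthenium carbene precatalyst. Ring A is closed as a six-membered carbocycle by ring-closing olefin metathesis of a 1,7-diene, with the gem-dimethyl group at C4 and the sp2 carbon C5 holding the two termini together. No stereocentre is created, and the C10 configuration from step 2 is untouched because C10 carries no hydrogen. The step needs chemoselectivity for the two terminal olefins over the trisubstituted C5=C6 bond; that bond lies between the quaternary carbons C4 and C10 and should be inert to both metathesis and the ruthenium hydride under these mild conditions.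

Step 8
Reactants: 11 (10S)-4,4,10-trimethyl-Δ5-octalin-9-one ethylene ketal
Product: 14 (5S,6S,10S)-6α-hydroxy-4,4,10β-trimethyl-trans-decalin-9-one, via alkylborane 12 (not isolated), via hydroxy ketal 13 (not isolated)
Conditions: BH3·THF (excess), THF, 0 → 40 °C; NaOH, H2O2, 0 °C → rt; then 2 M HCl, THF, rt
Reagents that add atoms: borane–tetrahydrofuran, [BH3-][O+]1CCCC1 (boron only in 12); hydrogen peroxide, OO; water, O
Why: Hydroboration–oxidation adds H and B syn across C5=C6 from the α-face, opposite the axial C10 methyl and the 4β-methyl, with boron on the less substituted C6; this sets the trans ring fusion (5α-H) and the equatorial 6α-hydroxyl together (oxidation with retention), and aqueous acid then hydrolyses the dioxolane to the C9 ketone.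

Step 9
Reactants: 14 (5S,6S,10S)-6α-hydroxy-4,4,10β-trimethyl-trans-decalin-9-one
Product: 16 (5S,6S,8R,10S)-6α-hydroxy-4,4,8α,10β-tetramethyl-trans-decalin-9-one, via dilithium enolate 15 (not isolated)
Conditions: LiN(i-Pr)2 (2.2 equiv), THF, −78 °C; MeI (1.05 equiv), −78 → −20 °C; then NaOMe (cat.), MeOH, rt
Reagents that add atoms: iodomethane, CI; lithium diisopropylamide, CC(C)[N-]C(C)C.[Li+] (lithium only in 15)
Why: Kinetic enolate alkylation: only C8 carries enolisable hydrogens because C10 is quaternary, the enolate is C-methylated while the lithium alkoxide stays inert at low temperature, and methoxide equilibration places the new methyl equatorial (8α), since an axial 8β-methyl would be syn-diaxial to the C10 methyl.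

Step 10
Reactants: 16 (5S,6S,8R,10S)-6α-hydroxy-4,4,8α,10β-tetramethyl-trans-decalin-9-one
Product: 17 (5S,6S,8R,10S)-4,4,8α,10β-tetramethyl-9-methylene-trans-decalin-6α-ol
Conditions: Ph3PCH3Br, KOt-Bu (excess), toluene, 90 °C
Reagents that add atoms: methyltriphenylphosphonium bromide, C[P+](c1ccccc1)(c1ccccc1)c1ccccc1.[Br-]
Why: Wittig methylenation in its potassium tert-butoxide/hot toluene variant for hindered ketones converts C9=O into the exocyclic olefin C9=C11; excess ylide tolerates the free hydroxyl and C8 stays at its thermodynamic configuration.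

Step 11
Reactants: 17 (5S,6S,8R,10S)-4,4,8α,10β-tetramethyl-9-methylene-trans-decalin-6α-ol
Product: 18 9α,11-epoxide of 17 (spiro-oxirane at C9 with oxygen α and C11 β)
Conditions: mCPBA, CH2Cl2/aq. NaHCO3, 0 °C
Reagents that add atoms: 3-chloroperbenzoic acid, OOC(=O)c1cccc(Cl)c1
Why: Prilezhaev epoxidation: the peracid should reach the exocyclic olefin from the α-face (axial direction), away from the axial C10 methyl that shields the β-face, so the oxygen becomes 9α and C11 9β, which sets C9.

Step 12
Reactants: 18 9α,11-epoxide of 17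
Product: 19 (5S,6S,8R,9R,10S)-9β-vinyl-4,4,8α,10β-tetramethyl-trans-decalin-6α,9α-diol
Conditions: Me3SI (4 equiv), n-BuLi (3.9 equiv), THF, −10 °C → rt
Reagents that add atoms: trimethylsulfonium iodide, C[S+](C)C.[I-]
Why: Sulfonium ylide homologation of an epoxide to an allylic alcohol: the ylide opens the oxirane at its methylene (C11) by SN2 and a second ylide equivalent triggers elimination of dimethyl sulfide to give the C11=C12 vinyl group; the C9–O bond is never broken, so the 9α-hydroxyl is retained.

Step 13
Reactants: 19 (5S,6S,8R,9R,10S)-9β-vinyl-4,4,8α,10β-tetramethyl-trans-decalin-6α,9α-diol; 20 3-bromofuran-2(5H)-one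
Product: 22 (5S,6S,8R,9R,10S)-6α,9α-dihydroxylabd-13-en-16,15-olide, via B-alkyl-9-BBN adduct 21 (not isolated)
Conditions: 9-BBN (2 equiv), THF, 0 °C → rt; then 20, PdCl2(dppf) (5 mol %), AsPh3, Cs2CO3, DMF/H2O, rt
Reagents that add atoms: 3-bromofuran-2(5H)-one (20), O=C1OCC=C1Br; 9-borabicyclo[3.3.1]nonane, B1C2CCCC1CCC2 (boron only in 21)
Why: Anti-Markovnikov hydroboration of the monosubstituted vinyl group with 9-BBN followed by B-alkyl Suzuki–Miyaura coupling with the α-bromobutenolide forms C12–C13 and installs the complete α-substituted butenolide; no stereocentre is involved and the hindered hydroxyls need no protection.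

Step 14
Reactants: 22 (5S,6S,8R,9R,10S)-6α,9α-dihydroxylabd-13-en-16,15-olide
Product: 23 (5S,6S,8R,9R,10S)-6α-acetoxy-9α-hydroxylabd-13-en-16,15-olide (target)
Conditions: Ac2O, pyridine, DMAP (cat.), CH2Cl2, rt
Reagents that add atoms: acetic anhydride, CC(=O)OC(C)=O
Why: DMAP-catalysed acylation acetylates the equatorial secondary 6α-hydroxyl, whereas the tertiary 9α-hydroxyl, flanked by the quaternary C10 and the substituted C8, should not react; no stereocentre is affected.

Compound list

1 | 2-methylcyclohexane-1,3-dione | CC1C(=O)CCCC1=O | starting material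
2 | allyl bromide | C=CCBr | starting material
3 | 2-methyl-2-(prop-2-en-1-yl)cyclohexane-1,3-dione | C=CCC1(C)C(=O)CCCC1=O | intermediate
4 | (2S,3S)-3-hydroxy-2-methyl-2-(prop-2-en-1-yl)cyclohexan-1-one | O[C@H]1CCCC(=O)[C@@]1(C)CC=C | intermediate
5 | (6S,7S)-6-methyl-6-(prop-2-en-1-yl)-1,4-dioxaspiro[4.5]decan-7-ol | O[C@H]1CCCC2(OCCO2)[C@@]1(C)CC=C | intermediate
6 | (6S)-6-methyl-6-(prop-2-en-1-yl)-1,4-dioxaspiro[4.5]decan-7-one | O=C1CCCC2(OCCO2)[C@@]1(C)CC=C | intermediate
7 | prenylmagnesium chloride ((3-methylbut-2-en-1-yl)magnesium chloride, THF solution) | CC(C)=CC[Mg]Cl | starting material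
8 | (6S,7R)-6-methyl-7-(2-methylbut-3-en-2-yl)-6-(prop-2-en-1-yl)-1,4-dioxaspiro[4.5]decan-7-ol (hydroxyl trans to the ring methyl) | C=CC(C)(C)[C@]1(O)CCCC2(OCCO2)[C@@]1(C)CC=C | intermediate
9 | (6S)-6-methyl-7-(2-methylbut-3-en-2-yl)-6-(prop-2-en-1-yl)-1,4-dioxaspiro[4.5]dec-7-ene | C=CC(C)(C)C1=CCCC2(OCCO2)[C@@]1(C)CC=C | intermediate
10 | ring-closed diene: (10S)-4,4,10-trimethyl-hexalin-9-one ethylene ketal with C2=C3 and C5=C6 | CC1(C)C=CC[C@@]2(C)C1=CCCC23OCCO3 | intermediate
11 | (10S)-4,4,10-trimethyl-Δ5-octalin-9-one ethylene ketal (C5=C6 only) | CC1(C)CCC[C@@]2(C)C1=CCCC23OCCO3 | intermediate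
12 | alkylborane: 6α-boryl-5α-H-4,4,10β-trimethyl-trans-decalin-9-one ethylene ketal (drawn as monomeric RBH2) | B[C@H]1CCC3(OCCO3)[C@@]2(C)CCCC(C)(C)[C@H]12 | intermediate
13 | hydroxy ketal: (5S,6S,10S)-6α-hydroxy-4,4,10β-trimethyl-trans-decalin-9-one ethylene ketal | O[C@H]1CCC3(OCCO3)[C@@]2(C)CCCC(C)(C)[C@H]12 | intermediate
14 | (5S,6S,10S)-6α-hydroxy-4,4,10β-trimethyl-trans-decalin-9-one | O[C@H]1CCC(=O)[C@@]2(C)CCCC(C)(C)[C@H]12 | intermediate
15 | dilithium enolate: C6 lithium alkoxide and C8=C9 lithium enolate of 14 | [Li]O[C@H]1CC=C(O[Li])[C@@]2(C)CCCC(C)(C)[C@H]12 | intermediate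
16 | (5S,6S,8R,10S)-6α-hydroxy-4,4,8α,10β-tetramethyl-trans-decalin-9-one | O[C@H]1C[C@@H](C)C(=O)[C@@]2(C)CCCC(C)(C)[C@H]12 | intermediate
17 | (5S,6S,8R,10S)-4,4,8α,10β-tetramethyl-9-methylene-trans-decalin-6α-ol | O[C@H]1C[C@@H](C)C(=C)[C@@]2(C)CCCC(C)(C)[C@H]12 | intermediate
18 | 9α,11-epoxide of 17 (spiro-oxirane at C9, oxygen α, C11 β) | O[C@H]1C[C@@H](C)[C@]3(CO3)[C@@]2(C)CCCC(C)(C)[C@H]12 | intermediate
19 | (5S,6S,8R,9R,10S)-9β-vinyl-4,4,8α,10β-tetramethyl-trans-decalin-6α,9α-diol | O[C@H]1C[C@@H](C)[C@](O)(C=C)[C@@]2(C)CCCC(C)(C)[C@H]12 | intermediate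
20 | 3-bromofuran-2(5H)-one | O=C1OCC=C1Br | starting material
21 | B-alkyl-9-BBN adduct of 19 (boron on C12) | O[C@H]1C[C@@H](C)[C@](O)(CCB3C4CCCC3CCC4)[C@@]2(C)CCCC(C)(C)[C@H]12 | intermediate
22 | (5S,6S,8R,9R,10S)-6α,9α-dihydroxylabd-13-en-16,15-olide | O[C@H]1C[C@@H](C)[C@](O)(CCC2=CCOC2=O)[C@@]2(C)CCCC(C)(C)[C@H]12 | intermediate
23 | (5S,6S,8R,9R,10S)-6α-acetoxy-9α-hydroxylabd-13-en-16,15-olide | CC(=O)O[C@H]1C[C@@H](C)[C@](O)(CCC2=CCOC2=O)[C@@]2(C)CCCC(C)(C)[C@H]12 | target

Total step count: 14
Longest linear sequence: 14 steps, from 1 to 23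

Three steps most likely to fail

Risk 1, step 13: transmetallation of the hindered γ-hydroxyalkyl borane may be slow, so that protodeboronation and base-mediated degradation of the bromobutenolide win. The fallback sets out from 19 and comes back to the route at 22; it builds the butenolide by carbonyl olefination instead of cross-coupling. Hydroboration of 19 with 9-BBN followed by NaOH/H2O2 would give the triol 9β-(2-hydroxyethyl)-4,4,8α,10β-tetramethyl-trans-decalin-6α,9α-diol F1. TEMPO (cat.)/PhI(OAc)2 in CH2Cl2 would oxidise only the primary hydroxyl to give the β-hydroxy aldehyde 2-(6α,9α-dihydroxy-4,4,8α,10β-tetramethyl-trans-decalin-9β-yl)acetaldehyde F2. Wittig reaction with the stabilised ylide 3-(triphenylphosphoranylidene)dihydrofuran-2(3H)-one in toluene at 80 °C would give the exocyclic α-alkylidene lactone (E)-6α,9α-dihydroxylabd-12-en-16,15-olide F3. RhCl3·3H2O (cat.) in refluxing EtOH would then move the exocyclic double bond into the lactone ring to give 22.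

Risk 2, step 12: the ylide may fail to attack the oxirane methylene, which sits next to the fully substituted C9 and C10 (neopentyl-type SN2), or base-induced isomerisation of the epoxide may compete. The fallback sets out from 17 and comes back to the route at 19; it makes the vinyl group by olefination of an aldehyde instead of epoxide opening. OsO4 (cat.)/NMO in acetone/H2O would dihydroxylate the exocyclic olefin of 17 from the α-face to give the triol 9β-(hydroxymethyl)-4,4,8α,10β-tetramethyl-trans-decalin-6α,9α-diol F4. TEMPO (cat.)/N-chlorosuccinimide/Bu4NCl in buffered CH2Cl2/H2O would oxidise the primary hydroxyl to give the α-hydroxy aldehyde 6α,9α-dihydroxy-4,4,8α,10β-tetramethyl-trans-decalin-9β-carbaldehyde F5. Ph3P=CH2 (from Ph3PCH3Br and KOt-Bu, THF, 0 °C) would then give 19.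

Risk 3, step 10: the ylide may enolise the doubly α-branched ketone instead of adding to it, so that the ketone returns on work-up. The fallback sets out from 16 and comes back to the route at 17; it is a Peterson olefination in two stages. Me3SiCH2Li with CeCl3 in THF at −78 °C would add to the carbonyl from the α-face to give the β-hydroxysilane 4,4,8α,10β-tetramethyl-9α-[(trimethylsilyl)methyl]-trans-decalin-6α,9β-diol F6. KH in THF at rt would then effect syn-elimination to 17.

Further compounds

F1 | step 13 | 9β-(2-hydroxyethyl)-4,4,8α,10β-tetramethyl-trans-decalin-6α,9α-diol | O[C@H]1C[C@@H](C)[C@](O)(CCO)[C@@]2(C)CCCC(C)(C)[C@H]12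
F2 | step 13 | 2-(6α,9α-dihydroxy-4,4,8α,10β-tetramethyl-trans-decalin-9β-yl)acetaldehyde | O[C@H]1C[C@@H](C)[C@](O)(CC=O)[C@@]2(C)CCCC(C)(C)[C@H]12
F3 | step 13 | (E)-6α,9α-dihydroxylabd-12-en-16,15-olide | O[C@H]1C[C@@H](C)[C@](O)(C/C=C3\CCOC3=O)[C@@]2(C)CCCC(C)(C)[C@H]12
F4 | step 12 | 9β-(hydroxymethyl)-4,4,8α,10β-tetramethyl-trans-decalin-6α,9α-diol | O[C@H]1C[C@@H](C)[C@](O)(CO)[C@@]2(C)CCCC(C)(C)[C@H]12
F5 | step 12 | 6α,9α-dihydroxy-4,4,8α,10β-tetramethyl-trans-decalin-9β-carbaldehyde | O[C@H]1C[C@@H](C)[C@](O)(C=O)[C@@]2(C)CCCC(C)(C)[C@H]12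
F6 | step 10 | 4,4,8α,10β-tetramethyl-9α-[(trimethylsilyl)methyl]-trans-decalin-6α,9β-diol | O[C@H]1C[C@@H](C)[C@@](O)(C[Si](C)(C)C)[C@@]2(C)CCCC(C)(C)[C@H]12
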